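**Retrosynthetic overview**
- The anisoate is put on last; the C6 carbinol comes from a hydroxyl-directed reduction of a β-hydroxy ketone, and the C4 carbinol from isopropyl addition to a cyclopentanone.
- The trans ring fusion (C5–H) comes from a stereospecific 1,2-hydride shift in an epoxy alcohol made from a bicyclic dienone.
- Both carbocycles form in one pot from an acyclic 1,4-diketone: aldol cyclodehydration closes the five-membered ring, then a divinylcyclopropane Cope rearrangement closes the seven-membered ring and creates the quaternary carbon.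
- The diketone comes from 2-methylfuran and a cyclopropylmethyl bromide, which comes from asymmetric cyclopropanation of a (Z)-dienol.
- Ring order: cyclopropane (chirality relay, consumed), then five- and seven-membered rings together.

Assumption: (2Z)-3-methylpent-2-en-4-yn-1-ol, both enantiomers of N,N,N′,N′-tetramethyltartramide and both enantiomers of the 2-methyl-CBS-oxazaborolidine are taken as commercial.

Atom labels used for the bicyclic compounds (daucane numbering): C1 = methyl-bearing ring-fusion carbon, C2, C3, C4 = carbon that ends with OH and isopropyl, C5 = other ring-fusion carbon, C6 = carbon that ends with the ester, C7, C8 = methyl-bearing alkene carbon, C9, C10.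

**Route**

Step 1
Reactants: 1 (2Z)-3-methylpent-2-en-4-yn-1-ol
Product: 2 (2Z)-3-methylpenta-2,4-dien-1-ol
Conditions: H2 (1 atm), Pd/CaCO3 poisoned with Pb(OAc)2, quinoline, EtOAc, 0 °C, stopped after 1 equiv H2
Reagents that add atoms: none
Why: Lindlar-type semihydrogenation reduces only the terminal alkyne to the vinyl group and leaves the Z trisubstituted alkene untouched, so CH2OH stays cis to the vinyl group.

Step 2
Reactants: 2 (2Z)-3-methylpenta-2,4-dien-1-ol
Product: 3 [(1R,2R)-2-ethenyl-2-methylcyclopropyl]methanol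
Conditions: Zn(CH2I)2·DME (from Et2Zn and CH2I2, 2.2 equiv), (4S,5S)-2-butyl-N,N,N′,N′-tetramethyl-1,3,2-dioxaborolane-4,5-dicarboxamide (1.2 equiv), CH2Cl2, −10 °C to rt; aq NH4Cl
Reagents that add atoms: diiodomethane, ICI
Why: Charette asymmetric Simmons–Smith cyclopropanation: the zinc alkoxide bound to the chiral dioxaborolane delivers CH2 to one face of the allylic-alcohol alkene only, syn-stereospecifically (CH2OH and vinyl stay cis), and the (S,S) ligand (antipode of the one that gives the (1S,2S) alcohol from cinnamyl alcohol) sets (1R,2R).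

Step 3
Reactants: 3 [(1R,2R)-2-ethenyl-2-methylcyclopropyl]methanol
Product: 4 (1R,2R)-2-(bromomethyl)-1-ethenyl-1-methylcyclopropane
Conditions: CBr4, PPh3, CH2Cl2, −20 to 0 °C
Reagents that add atoms: carbon tetrabromide, BrC(Br)(Br)Br
Why: Appel bromination proceeds by SN2 displacement at the primary carbon without a free cyclopropylcarbinyl cation, so the ring and its two stereocentres are untouched.

Step 4
Reactants: 4 (1R,2R)-2-(bromomethyl)-1-ethenyl-1-methylcyclopropane; 5 2-methylfuran
Product: 7 2-{[(1S,2R)-2-ethenyl-2-methylcyclopropyl]methyl}-5-methylfuran, via (5-methylfuran-2-yl)lithium 6 (not isolated)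
Conditions: 5, n-BuLi, THF, −20 to 0 °C; then 4, DMPU, −78 °C to rt
Reagents that add atoms: none
Why: α-lithiation of the furan followed by SN2 alkylation with the primary bromide installs the furan as a masked 1,4-diketone; no stereocentre is involved (the descriptor change is only a priority change).

Step 5
Reactants: 7 2-{[(1S,2R)-2-ethenyl-2-methylcyclopropyl]methyl}-5-methylfuran
Product: 8 1-[(1S,2R)-2-ethenyl-2-methylcyclopropyl]hexane-2,5-dione
Conditions: AcOH/H2O (3:1), H2SO4 (5 mol%), 70 °C
Reagents that add atoms: water, O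
Why: acid-catalysed hydrolysis of a 2,5-dialkylfuran (reverse Paal–Knorr) gives the 1,4-diketone, the electron-rich furan being protonated far more readily than the vinyl group; stereocentres untouched.

Step 6 (key step)
Reactants: 8 1-[(1S,2R)-2-ethenyl-2-methylcyclopropyl]hexane-2,5-dione
Product: 10 (3aR)-3a,6-dimethyl-3,3a,4,7-tetrahydroazulen-1(2H)-one, via cyclopentenone 9 (not isolated)
Conditions: KOH (20 mol%), MeOH, 55 °C; then AcOH (20 mol%), solvent switch to toluene, 120 °C (sealed), one pot
Reagents that add atoms: none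
Why: Proposed new method: a jasmone-type intramolecular aldol condensation closes the cyclopentenone 9, whose enone C=C is then cis to the vinyl group on the cyclopropane, so the divinylcyclopropane–cycloheptadiene (Cope) rearrangement through the boat transition state closes the seven-membered ring and transfers the cyclopropane chirality to the quaternary C1 (R); the closest known reactions are base-mediated cyclodehydration of 2,5-diketones and the Cope rearrangement of (2-vinylcyclopropyl)enones.

Step 7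
Reactants: 10 (3aR)-3a,6-dimethyl-3,3a,4,7-tetrahydroazulen-1(2H)-one
Product: 11 (1S,3aR)-3a,6-dimethyl-1,2,3,3a,4,7-hexahydroazulen-1-ol
Conditions: (R)-2-methyl-CBS-oxazaborolidine (20 mol%), catecholborane, toluene, −78 °C
Reagents that add atoms: none
Why: Corey–Bakshi–Shibata reduction gives reagent-controlled 1,2-hydride delivery (alkenyl side as the large group), setting the C4 carbinol S with OH on the face of the C1 methyl.

Step 8
Reactants: 11 (1S,3aR)-3a,6-dimethyl-1,2,3,3a,4,7-hexahydroazulen-1-ol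
Product: 12 (1S,3aR,8R,8aR)-8,8a-epoxy-3a,6-dimethyl-1,2,3,3a,4,7,8,8a-octahydroazulen-1-ol
Conditions: VO(acac)2 (5 mol%), t-BuOOH, CH2Cl2, 0 °C to rt
Reagents that add atoms: tert-butyl hydroperoxide, CC(C)(C)OO
Why: hydroxyl-directed vanadium-catalysed epoxidation delivers oxygen to the C5=C6 face syn to the C4 hydroxyl and leaves the remote C8=C9 alkene alone.

Step 9
Reactants: 12 (1S,3aR,8R,8aR)-8,8a-epoxy-3a,6-dimethyl-1,2,3,3a,4,7,8,8a-octahydroazulen-1-ol
Product: 14 (3aR,8R,8aS)-3a,6-dimethyl-8-[(triethylsilyl)oxy]-3,3a,4,7,8,8a-hexahydroazulen-1(2H)-one, via triethylsilyl ether 13 (not isolated)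
Conditions: Et3SiOTf (2.2 equiv), i-Pr2NEt, CH2Cl2, −78 to −40 °C
Reagents that add atoms: triethylsilyl trifluoromethanesulfonate, CC[Si](CC)(CC)OS(=O)(=O)C(F)(F)F
Why: Jung non-aldol aldol (epoxy silyl ether semipinacol) rearrangement: the tertiary C5–O bond of the silyl-activated epoxide opens while the anti-periplanar C4–H shifts to C5 with inversion, so hydrogen enters C5 on the face opposite the epoxide oxygen and the C1 methyl (trans ring fusion), and the epoxide oxygen stays on C6 as its silyl ether.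

Step 10
Reactants: 14 (3aR,8R,8aS)-3a,6-dimethyl-8-[(triethylsilyl)oxy]-3,3a,4,7,8,8a-hexahydroazulen-1(2H)-one
Product: 16 (3R,3aS,4R,8aR)-6,8a-dimethyl-3-(propan-2-yl)-1,2,3,3a,4,5,8,8a-octahydroazulene-3,4-diol, via triethylsilyl ether 15 (not isolated)
Conditions: i-PrMgCl, CeCl3, THF, −78 to −20 °C; then 1 M aq HCl/THF, rt
Reagents that add atoms: isopropylmagnesium chloride, CC(C)[Mg]Cl
Why: organocerium (Imamoto) 1,2-addition to the enolisable cyclopentanone occurs anti to the adjacent C5–C6 branch and the C1 methyl, placing isopropyl trans and the new OH cis to them (C4 R); dilute acid then removes the silyl ether.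

Step 11
Reactants: 16 (3R,3aS,4R,8aR)-6,8a-dimethyl-3-(propan-2-yl)-1,2,3,3a,4,5,8,8a-octahydroazulene-3,4-diol
Product: 17 (3R,3aR,8aR)-3-hydroxy-6,8a-dimethyl-3-(propan-2-yl)-1,2,3,3a,8,8a-hexahydroazulen-4(5H)-one
Conditions: Dess–Martin periodinane, NaHCO3, CH2Cl2, 0 °C
Reagents that add atoms: none
Why: Dess–Martin oxidation converts the only secondary alcohol (tertiary OH inert) to the ketone, erasing the wrongly configured C6 carbinol under buffered conditions that do not epimerise C5.

Step 12
Reactants: 17 (3R,3aR,8aR)-3-hydroxy-6,8a-dimethyl-3-(propan-2-yl)-1,2,3,3a,8,8a-hexahydroazulen-4(5H)-one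
Product: 18 jaeschkeanadiol, (3R,3aS,4S,8aR)-6,8a-dimethyl-3-(propan-2-yl)-1,2,3,3a,4,5,8,8a-octahydroazulene-3,4-diol
Conditions: Me4NBH(OAc)3, MeCN/AcOH (1:1), −30 °C
Reagents that add atoms: none
Why: Evans–Saksena hydroxyl-directed reduction: the acetoxyborohydride bound to the C4 oxygen delivers hydride intramolecularly to the near face of the C6 ketone, giving the 6S carbinol.

Step 13
Reactants: 18 jaeschkeanadiol; 19 4-methoxybenzoyl chloride
Product: 20 Fertidin, (3R,3aS,4S,8aR)-3-hydroxy-6,8a-dimethyl-3-(propan-2-yl)-1,2,3,3a,4,5,8,8a-octahydroazulen-4-yl 4-methoxybenzoate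
Conditions: Et3N, DMAP (cat.), CH2Cl2, 0 °C to rt
Reagents that add atoms: none
Why: DMAP-catalysed acylation (nucleophilic acyl substitution) esterifies the secondary alcohol only, the tertiary C4 hydroxyl being too hindered, and touches no stereocentre.

**Compound list**

1 | (2Z)-3-methylpent-2-en-4-yn-1-ol | OC/C=C(/C)C#C | starting material
2 | (2Z)-3-methylpenta-2,4-dien-1-ol | OC/C=C(/C)C=C | intermediate
3 | [(1R,2R)-2-ethenyl-2-methylcyclopropyl]methanol (CH2OH cis to vinyl) | OC[C@@H]1C[C@]1(C)C=C | intermediate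
4 | (1R,2R)-2-(bromomethyl)-1-ethenyl-1-methylcyclopropane | BrC[C@@H]1C[C@]1(C)C=C | intermediate
5 | 2-methylfuran | Cc1ccco1 | starting material
6 | (5-methylfuran-2-yl)lithium | [Li]c1ccc(C)o1 | intermediate (not isolated)
7 | 2-{[(1S,2R)-2-ethenyl-2-methylcyclopropyl]methyl}-5-methylfuran | Cc1ccc(C[C@@H]2C[C@]2(C)C=C)o1 | intermediate
8 | 1-[(1S,2R)-2-ethenyl-2-methylcyclopropyl]hexane-2,5-dione | CC(=O)CCC(=O)C[C@@H]1C[C@]1(C)C=C | intermediate
9 | 2-[(1R,2R)-2-ethenyl-2-methylcyclopropyl]-3-methylcyclopent-2-en-1-one | CC1=C(C(=O)CC1)[C@@H]2C[C@]2(C)C=C | intermediate (not isolated)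
10 | (3aR)-3a,6-dimethyl-3,3a,4,7-tetrahydroazulen-1(2H)-one | O=C1CC[C@]2(C)CC=C(C)CC=C12 | intermediate
11 | (1S,3aR)-3a,6-dimethyl-1,2,3,3a,4,7-hexahydroazulen-1-ol | O[C@H]1CC[C@]2(C)CC=C(C)CC=C12 | intermediate
12 | (1S,3aR,8R,8aR)-8,8a-epoxy-3a,6-dimethyl-1,2,3,3a,4,7,8,8a-octahydroazulen-1-ol (epoxide O cis to OH and to the angular methyl) | O[C@H]1CC[C@]2(C)CC=C(C)C[C@H]3O[C@@]123 | intermediate
13 | triethylsilyl ether of 12 | CC[Si](CC)(CC)O[C@H]1CC[C@]2(C)CC=C(C)C[C@H]3O[C@@]123 | intermediate (not isolated)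
14 | (3aR,8R,8aS)-3a,6-dimethyl-8-[(triethylsilyl)oxy]-3,3a,4,7,8,8a-hexahydroazulen-1(2H)-one | CC[Si](CC)(CC)O[C@@H]1CC(C)=CC[C@@]2(C)CCC(=O)[C@H]12 | intermediate
15 | (3R,3aS,4R,8aR)-6,8a-dimethyl-3-(propan-2-yl)-4-[(triethylsilyl)oxy]-1,2,3,3a,4,5,8,8a-octahydroazulen-3-ol | CC[Si](CC)(CC)O[C@@H]1CC(C)=CC[C@@]2(C)CC[C@@](O)(C(C)C)[C@H]12 | intermediate (not isolated)
16 | (3R,3aS,4R,8aR)-6,8a-dimethyl-3-(propan-2-yl)-1,2,3,3a,4,5,8,8a-octahydroazulene-3,4-diol (6-epi-jaeschkeanadiol) | O[C@@H]1CC(C)=CC[C@@]2(C)CC[C@@](O)(C(C)C)[C@H]12 | intermediate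
17 | (3R,3aR,8aR)-3-hydroxy-6,8a-dimethyl-3-(propan-2-yl)-1,2,3,3a,8,8a-hexahydroazulen-4(5H)-one | O=C1CC(C)=CC[C@@]2(C)CC[C@@](O)(C(C)C)[C@H]12 | intermediate
18 | jaeschkeanadiol, (3R,3aS,4S,8aR)-6,8a-dimethyl-3-(propan-2-yl)-1,2,3,3a,4,5,8,8a-octahydroazulene-3,4-diol | O[C@H]1CC(C)=CC[C@@]2(C)CC[C@@](O)(C(C)C)[C@H]12 | intermediate
19 | 4-methoxybenzoyl chloride | COc1ccc(C(Cl)=O)cc1 | starting material
20 | Fertidin | COc1ccc(C(=O)O[C@H]2CC(C)=CC[C@@]3(C)CC[C@@](O)(C(C)C)[C@H]23)cc1 | target

**Totals and risks**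

Total steps: 13. Longest linear sequence: 13 (1 to 20; 5 and 19 enter as commercial side inputs).

Steps most likely to fail:

1. Step 6 (aldol condensation/Cope cascade). The aldol may close through the methyl enolate instead, or the base may isomerise the skipped dienone before it is neutralised. Fallback, setting out from 3 and rejoining at 10: build the cyclopentenone by carbonylative [2+2+1] chemistry instead of aldol chemistry. Dess–Martin oxidation of 3 gives (1R,2R)-2-ethenyl-2-methylcyclopropane-1-carbaldehyde F1, used at once because cis-2-vinylcyclopropanecarbaldehydes equilibrate with dihydrooxepines. Dimethyl (1-diazo-2-oxopropyl)phosphonate with K2CO3 in MeOH converts it into (1S,2R)-2-ethenyl-1-ethynyl-2-methylcyclopropane F2. n-BuLi then MeI gives (1R,2R)-2-ethenyl-2-methyl-1-(prop-1-yn-1-yl)cyclopropane F3. A Pauson–Khand reaction of F3 with ethylene and CO (Co2(CO)8, toluene, 120 °C, autoclave) places the bulkier cyclopropyl group next to the carbonyl, giving 9, which rearranges under the same conditions to 10.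

2. Step 10 (isopropyl addition to a hindered, enolisable β-silyloxy ketone). Enolisation, reduction by the Grignard reagent or loss of the silyloxy group may compete. Fallback, setting out from 14 and rejoining at 15: use an sp2 nucleophile and reduce afterwards. 2-Propenylmagnesium bromide with CeCl3 gives (3S,3aS,4R,8aR)-6,8a-dimethyl-3-(prop-1-en-2-yl)-4-[(triethylsilyl)oxy]-1,2,3,3a,4,5,8,8a-octahydroazulen-3-ol F4. Hydrogenation with RhCl(PPh3)3 saturates only its 1,1-disubstituted alkene and leaves the trisubstituted ring alkene, giving 15, which is desilylated to 16 as in the main route.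

3. Step 5 (hot aqueous acid next to a vinylcyclopropane). Fallback, setting out from 7 and rejoining at 8: open the furan oxidatively instead of hydrolytically. NBS with NaHCO3 in aqueous acetone at −20 °C gives (3Z)-1-[(1S,2R)-2-ethenyl-2-methylcyclopropyl]hex-3-ene-2,5-dione F5. Zinc dust in aqueous NH4Cl/THF then reduces the ene-dione C=C to give 8.

**Further compounds**

F1 | step 6 | (1R,2R)-2-ethenyl-2-methylcyclopropane-1-carbaldehyde | O=C[C@@H]1C[C@]1(C)C=C
F2 | step 6 | (1S,2R)-2-ethenyl-1-ethynyl-2-methylcyclopropane | C#C[C@@H]1C[C@]1(C)C=C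
F3 | step 6 | (1R,2R)-2-ethenyl-2-methyl-1-(prop-1-yn-1-yl)cyclopropane | CC#C[C@@H]1C[C@]1(C)C=C
F4 | step 10 | (3S,3aS,4R,8aR)-6,8a-dimethyl-3-(prop-1-en-2-yl)-4-[(triethylsilyl)oxy]-1,2,3,3a,4,5,8,8a-octahydroazulen-3-ol | CC[Si](CC)(CC)O[C@@H]1CC(C)=CC[C@@]2(C)CC[C@@](O)(C(C)=C)[C@H]12
F5 | step 5 | (3Z)-1-[(1S,2R)-2-ethenyl-2-methylcyclopropyl]hex-3-ene-2,5-dione | CC(=O)/C=C\C(=O)C[C@@H]1C[C@]1(C)C=C
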